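**Strategy.** Halimane numbering: ring A = C1–C5/C10, ring B = C5–C10. The route rests on cutting the unsubstituted ethano bridge C2–C3 out of ring A: C4 (quaternary, ester-bearing) and C1 (the vinylic CH of the C1=C10 olefin) are 1,4-related through C5–C10 and both can be made reactive on a ring-B cyclohexane. In the key step the C4 ester enolate adds to phenyl vinyl sulfone (C3–C4, C4 set by allylic strain) and the C2 sulfonyl carbanion displaces the iodide of an axial CH2I on C10 (C1–C2). The precursor is a monocyclic iodo silyl ether; its C10 oxygen, cis to H-5, later leaves only toward C1.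

Key step: step 6

Remark: in step 1 the ligand enantiomer is the one that delivers methyl to give the 3R adduct.
Remark: the sulfonyl-bearing carbon of 15 should form as an epimer mixture and is drawn without a descriptor; it is removed in step 7.

Step 1
Reactants: 1 2-methylcyclohex-2-en-1-one; 2 allyl bromide
Product: 5 (2S,3R)-2,3-dimethyl-2-(prop-2-en-1-yl)cyclohexan-1-one, via dimethylaluminium enolate 3 (not isolated), via lithium aluminate enolate 4 (not isolated)
Conditions: Me3Al, CuTC (cat.), chiral phosphoramidite (cat.), Et2O, −30 °C; then MeLi, HMPA, allyl bromide, THF, −30 °C → rt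
Reagents that add atoms: trimethylaluminium C[Al](C)C
Why: Copper-catalysed asymmetric conjugate addition, in which the ligand fixes C3 (3R, the later C8), followed by allylation of the aluminate enolate anti to the new methyl, so that the quaternary C2 (2S, the later C9) carries its methyl cis to the C3 methyl.

Step 2
Reactants: 6 methyl (S)-lactate
Product: 7 methyl (2S)-2-{[(trifluoromethyl)sulfonyl]oxy}propanoate
Conditions: Tf2O, 2,6-lutidine, CH2Cl2, −78 → 0 °C; used at once
Reagents that add atoms: trifluoromethanesulfonic anhydride O=S(=O)(OS(=O)(=O)C(F)(F)F)C(F)(F)F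
Why: O-Sulfonylation of the secondary alcohol (retention at carbon) gives an SN2 electrophile reactive enough for a hindered ketone enolate.

Step 3
Reactants: 5 (2S,3R)-2,3-dimethyl-2-(prop-2-en-1-yl)cyclohexan-1-one; 7 methyl (2S)-2-{[(trifluoromethyl)sulfonyl]oxy}propanoate
Product: 9 methyl (2S)-2-[(1S,3S,4R)-3,4-dimethyl-2-oxo-3-(prop-2-en-1-yl)cyclohexyl]propanoate, via lithium enolate 8 (not isolated)
Conditions: LDA, THF, −78 °C; then 7, −78 → −20 °C
Reagents that add atoms: none
Why: Enolate alkylation: the enolate can only form on the CH2 side, and the SN2 step (inversion at the lactate carbon) should place the side chain equatorial, anti to the axial methyl of the quaternary carbon, which is also the thermodynamic arrangement; the propanoate α-centre is of no consequence because it is planarised in step 6.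

Step 4
Reactants: 9 methyl (2S)-2-[(1S,3S,4R)-3,4-dimethyl-2-oxo-3-(prop-2-en-1-yl)cyclohexyl]propanoate
Product: 10 methyl (2S)-2-[(3S,4S,7R,8S)-7,8-dimethyl-8-(prop-2-en-1-yl)-1-oxaspiro[2.5]octan-4-yl]propanoate
Conditions: Me3S+ I−, n-BuLi, THF, −10 °C → rt
Reagents that add atoms: trimethylsulfonium iodide C[S+](C)C.[I-]
Why: Corey–Chaykovsky epoxidation: the small sulfonium ylide should add axially, on the face opposite the axial methyl of the neighbouring quaternary carbon, so the new CH2 (C1) is axial and the C10 oxygen equatorial, cis to H-5.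

Step 5
Reactants: 10 methyl (2S)-2-[(3S,4S,7R,8S)-7,8-dimethyl-8-(prop-2-en-1-yl)-1-oxaspiro[2.5]octan-4-yl]propanoate
Product: 11 methyl (2S)-2-[(1S,2S,3S,4R)-2-(iodomethyl)-3,4-dimethyl-3-(prop-2-en-1-yl)-2-[(trimethylsilyl)oxy]cyclohexyl]propanoate
Conditions: TMSI, CH2Cl2, −78 → −40 °C
Reagents that add atoms: iodotrimethylsilane C[Si](C)(C)I
Why: Silyl iodide opening of the 2,2-disubstituted oxirane: O-silylation and SN2 attack of iodide at the CH2 give the tertiary silyl ether with retention at C10 and turn the tied-back epoxide into a freely rotating primary iodide, which the ring closure of step 6 needs for an in-line displacement.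

Step 6
Reactants: 11 methyl (2S)-2-[(1S,2S,3S,4R)-2-(iodomethyl)-3,4-dimethyl-3-(prop-2-en-1-yl)-2-[(trimethylsilyl)oxy]cyclohexyl]propanoate; 12 phenyl vinyl sulfone
Product: 15 methyl (1S,4aS,5S,6R,8aS)-1,5,6-trimethyl-3-(phenylsulfonyl)-5-(prop-2-en-1-yl)-4a-[(trimethylsilyl)oxy]decahydronaphthalene-1-carboxylate, via lithium ketene acetal 13 (not isolated), via lithiated Michael adduct 14 (not isolated)
Conditions: LDA, THF, −78 °C; 12 (1.0 equiv), −78 °C; then DMPU, → rt
Reagents that add atoms: none
Why: LDA gives the tetrasubstituted lithium ketene acetal 13, which adds to phenyl vinyl sulfone (C3–C4), and the α-sulfonyl carbanion 14 then closes ring A by SN2 displacement of the primary iodide (C1–C2); the vinyl sulfone acts as an ethylene unit that is acceptor at C3 and donor at C2. The closest known reaction types are the Michael-initiated ring closure (MIRC), enolate additions to vinyl sulfones and sulfone-carbanion cycloalkylations. Ring A closes 6-exo-tet through a chair in which the axial CH2I on C10 and the equatorial side chain on C5 are gauche, so the decalin is cis-fused with the C10 oxygen cis to H-5; C10 carries no hydrogen, so no E2 can compete. The new quaternary centre C4 is controlled by allylic 1,3-strain in 13: H-5 eclipses the ketene acetal oxygen and the acceptor should approach anti to the fully substituted C10, which gives the 4S configuration of the target (methyl on the side of H-5). The step needs face selectivity at C4 and mono-addition; the first rests on the size difference between C10 and C6, the second on the quaternary C4 (no proton is left to relay a second addition) and on one equivalent of sulfone. The sulfonyl carbon forms as a mixture, which does not matter.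

Step 7
Reactants: 15 methyl (1S,4aS,5S,6R,8aS)-1,5,6-trimethyl-3-(phenylsulfonyl)-5-(prop-2-en-1-yl)-4a-[(trimethylsilyl)oxy]decahydronaphthalene-1-carboxylate
Product: 16 methyl (1S,4aS,5S,6R,8aS)-4a-hydroxy-1,5,6-trimethyl-5-(prop-2-en-1-yl)decahydronaphthalene-1-carboxylate
Conditions: Na(Hg) 6%, Na2HPO4, MeOH/THF, −20 → 0 °C; then citric acid, MeOH, rt
Reagents that add atoms: none
Why: Reductive desulfonylation by electron transfer from sodium amalgam removes the activating group, and mild methanolysis of the trimethylsilyl ether frees the tertiary alcohol; only the vanishing sulfonyl carbon is touched.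

Step 8
Reactants: 16 methyl (1S,4aS,5S,6R,8aS)-4a-hydroxy-1,5,6-trimethyl-5-(prop-2-en-1-yl)decahydronaphthalene-1-carboxylate
Product: 17 methyl (1S,5S,6R,8aR)-1,5,6-trimethyl-5-(prop-2-en-1-yl)-1,2,3,5,6,7,8,8a-octahydronaphthalene-1-carboxylate
Conditions: SOCl2, pyridine, CH2Cl2, −20 → 0 °C
Reagents that add atoms: none
Why: Chlorosulfite formation and pyridine-induced anti E2 elimination: in the cis-fused carbinol the only hydrogen that can become antiperiplanar to the C10–O bond is on C1 (H-5 is cis, C9 is quaternary), so the C1=C10 olefin should form regiospecifically.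

Step 9
Reactants: 17 methyl (1S,5S,6R,8aR)-1,5,6-trimethyl-5-(prop-2-en-1-yl)-1,2,3,5,6,7,8,8a-octahydronaphthalene-1-carboxylate
Product: 18 methyl (1S,5S,6R,8aR)-1,5,6-trimethyl-5-(3-oxopropyl)-1,2,3,5,6,7,8,8a-octahydronaphthalene-1-carboxylate
Conditions: PdCl2(PhCN)2 (cat.), CuCl2·2H2O (cat.), AgNO2 (cat.), t-BuOH/MeNO2, O2 (1 atm), rt
Reagents that add atoms: dioxygen O=O
Why: Nitrite-modified, aldehyde-selective Wacker oxidation of the unbiased terminal alkene should give the anti-Markovnikov aldehyde, while the hindered trisubstituted ring olefin stays inert.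

Step 10
Reactants: 18 methyl (1S,5S,6R,8aR)-1,5,6-trimethyl-5-(3-oxopropyl)-1,2,3,5,6,7,8,8a-octahydronaphthalene-1-carboxylate
Product: 19 methyl (1S,5S,6R,8aR)-5-(but-3-yn-1-yl)-1,5,6-trimethyl-1,2,3,5,6,7,8,8a-octahydronaphthalene-1-carboxylate
Conditions: Ohira–Bestmann reagent, K2CO3, MeOH, 0 °C → rt
Reagents that add atoms: dimethyl (1-diazo-2-oxopropyl)phosphonate CC(=O)C(=[N+]=[N-])P(=O)(OC)OC
Why: Ohira–Bestmann (Seyferth–Gilbert) homologation converts the aldehyde into the terminal alkyne under conditions that leave the methyl ester unchanged.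

Step 11
Reactants: 19 methyl (1S,5S,6R,8aR)-5-(but-3-yn-1-yl)-1,5,6-trimethyl-1,2,3,5,6,7,8,8a-octahydronaphthalene-1-carboxylate
Product: 22 methyl (1S,5S,6R,8aR)-5-[(3E)-5-hydroxy-3-methylpent-3-en-1-yl]-1,5,6-trimethyl-1,2,3,5,6,7,8,8a-octahydronaphthalene-1-carboxylate, via alkenyldimethylalane 20 (not isolated), via lithium butyl alanate 21 (not isolated)
Conditions: Me3Al, Cp2ZrCl2 (cat.), H2O (1 equiv), CH2Cl2, −23 °C; volatiles removed; n-BuLi, THF, −78 °C; (CH2O)n, −78 °C → rt
Reagents that add atoms: trimethylaluminium C[Al](C)C; formaldehyde (as paraformaldehyde) C=O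
Why: Negishi zirconium-catalysed carboalumination adds Me and Al syn across the alkyne (Me to the internal carbon), and the alanate is hydroxymethylated with retention, so the trisubstituted olefin is E; the axial neopentyl ester should be too hindered to react at these temperatures.

Step 12
Reactants: 22 methyl (1S,5S,6R,8aR)-5-[(3E)-5-hydroxy-3-methylpent-3-en-1-yl]-1,5,6-trimethyl-1,2,3,5,6,7,8,8a-octahydronaphthalene-1-carboxylate
Product: 23 methyl (1S,5S,6R,8aR)-5-[(3E)-5-(formyloxy)-3-methylpent-3-en-1-yl]-1,5,6-trimethyl-1,2,3,5,6,7,8,8a-octahydronaphthalene-1-carboxylate (CNP0188193.1)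
Conditions: HCO2H, DCC, DMAP (cat.), CH2Cl2, 0 °C
Reagents that add atoms: formic acid OC=O
Why: Steglich-type formylation of the primary allylic alcohol under neutral conditions should give the formate without allylic ionisation.

**Compound list**

1 | 2-methylcyclohex-2-en-1-one | CC1=CCCCC1=O | starting material
2 | allyl bromide | C=CCBr | starting material
3 | dimethyl{[(3R)-2,3-dimethylcyclohex-1-en-1-yl]oxy}alumane | C[Al](C)OC1=C(C)[C@H](C)CCC1 | intermediate (not isolated)
4 | lithium trimethyl{[(3R)-2,3-dimethylcyclohex-1-en-1-yl]oxy}aluminate | [Li+].C[Al-](C)(C)OC1=C(C)[C@H](C)CCC1 | intermediate (not isolated)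
5 | (2S,3R)-2,3-dimethyl-2-(prop-2-en-1-yl)cyclohexan-1-one | O=C1CCC[C@@H](C)[C@]1(C)CC=C | intermediate
6 | methyl (S)-lactate | C[C@H](O)C(=O)OC | starting material
7 | methyl (2S)-2-{[(trifluoromethyl)sulfonyl]oxy}propanoate | C[C@H](OS(=O)(=O)C(F)(F)F)C(=O)OC | intermediate
8 | lithium (5R,6S)-5,6-dimethyl-6-(prop-2-en-1-yl)cyclohex-1-en-1-olate | [Li]OC1=CCC[C@@H](C)[C@]1(C)CC=C | intermediate (not isolated)
9 | methyl (2S)-2-[(1S,3S,4R)-3,4-dimethyl-2-oxo-3-(prop-2-en-1-yl)cyclohexyl]propanoate | COC(=O)[C@@H](C)[C@@H]1CC[C@@H](C)[C@](C)(CC=C)C1=O | intermediate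
10 | methyl (2S)-2-[(3S,4S,7R,8S)-7,8-dimethyl-8-(prop-2-en-1-yl)-1-oxaspiro[2.5]octan-4-yl]propanoate | COC(=O)[C@@H](C)[C@@H]1CC[C@@H](C)[C@](C)(CC=C)[C@]12CO2 | intermediate
11 | methyl (2S)-2-[(1S,2S,3S,4R)-2-(iodomethyl)-3,4-dimethyl-3-(prop-2-en-1-yl)-2-[(trimethylsilyl)oxy]cyclohexyl]propanoate | COC(=O)[C@@H](C)[C@@H]1CC[C@@H](C)[C@](C)(CC=C)[C@@]1(CI)O[Si](C)(C)C | intermediate
12 | phenyl vinyl sulfone | C=CS(=O)(=O)c1ccccc1 | starting material
13 | lithium ketene acetal (ester enolate) of 11 | COC(O[Li])=C(C)[C@@H]1CC[C@@H](C)[C@](C)(CC=C)[C@@]1(CI)O[Si](C)(C)C | intermediate (not isolated)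
14 | lithiated Michael adduct (α-sulfonyl carbanion, C4 quaternary, 4S) | COC(=O)[C@@](C)(CC([Li])S(=O)(=O)c1ccccc1)[C@@H]2CC[C@@H](C)[C@](C)(CC=C)[C@@]2(CI)O[Si](C)(C)C | intermediate (not isolated)
15 | methyl (1S,4aS,5S,6R,8aS)-1,5,6-trimethyl-3-(phenylsulfonyl)-5-(prop-2-en-1-yl)-4a-[(trimethylsilyl)oxy]decahydronaphthalene-1-carboxylate (epimers at C3) | COC(=O)[C@@]1(C)CC(S(=O)(=O)c2ccccc2)C[C@]3(O[Si](C)(C)C)[C@H]1CC[C@@H](C)[C@]3(C)CC=C | intermediate
16 | methyl (1S,4aS,5S,6R,8aS)-4a-hydroxy-1,5,6-trimethyl-5-(prop-2-en-1-yl)decahydronaphthalene-1-carboxylate | COC(=O)[C@@]1(C)CCC[C@]2(O)[C@H]1CC[C@@H](C)[C@]2(C)CC=C | intermediate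
17 | methyl (1S,5S,6R,8aR)-1,5,6-trimethyl-5-(prop-2-en-1-yl)-1,2,3,5,6,7,8,8a-octahydronaphthalene-1-carboxylate | COC(=O)[C@@]1(C)CCC=C2[C@H]1CC[C@@H](C)[C@]2(C)CC=C | intermediate
18 | methyl (1S,5S,6R,8aR)-1,5,6-trimethyl-5-(3-oxopropyl)-1,2,3,5,6,7,8,8a-octahydronaphthalene-1-carboxylate | COC(=O)[C@@]1(C)CCC=C2[C@H]1CC[C@@H](C)[C@]2(C)CCC=O | intermediate
19 | methyl (1S,5S,6R,8aR)-5-(but-3-yn-1-yl)-1,5,6-trimethyl-1,2,3,5,6,7,8,8a-octahydronaphthalene-1-carboxylate | COC(=O)[C@@]1(C)CCC=C2[C@H]1CC[C@@H](C)[C@]2(C)CCC#C | intermediate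
20 | (E)-alkenyldimethylalane from syn-methylalumination of 19 | COC(=O)[C@@]1(C)CCC=C2[C@H]1CC[C@@H](C)[C@]2(C)CC/C(C)=C/[Al](C)C | intermediate (not isolated)
21 | lithium butyl(dimethyl)alkenylalanate of 20 | COC(=O)[C@@]1(C)CCC=C2[C@H]1CC[C@@H](C)[C@]2(C)CC/C(C)=C/[Al-](C)(C)CCCC.[Li+] | intermediate (not isolated)
22 | methyl (1S,5S,6R,8aR)-5-[(3E)-5-hydroxy-3-methylpent-3-en-1-yl]-1,5,6-trimethyl-1,2,3,5,6,7,8,8a-octahydronaphthalene-1-carboxylate | COC(=O)[C@@]1(C)CCC=C2[C@H]1CC[C@@H](C)[C@]2(C)CC/C(C)=C/CO | intermediate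
23 | methyl (1S,5S,6R,8aR)-5-[(3E)-5-(formyloxy)-3-methylpent-3-en-1-yl]-1,5,6-trimethyl-1,2,3,5,6,7,8,8a-octahydronaphthalene-1-carboxylate | COC(=O)[C@@]1(C)CCC=C2[C@H]1CC[C@@H](C)[C@]2(C)CC/C(C)=C/COC=O | target

**Step count.** Total: 12 steps. Longest linear sequence: 11 steps (1, 3–12); step 2 is a one-step side branch.

**Steps most likely to fail**

Step 6 (key step). The ring closure is a displacement at a CH2I carbon next to a fully substituted, oxygen-bearing carbon and may be slow. The sulfonyl carbanion could then add to a second sulfone or be quenched open-chain, and the face selectivity of the first bond at C4 may be incomplete. Fallback, setting out from ketone 5 and rejoining at 17: kinetic enolisation and triflation (LDA, PhNTf2) should give the enol triflate F1. Stille coupling with tributyl(vinyl)stannane (Pd(PPh3)4, LiCl) should give the 1-vinylcyclohexene diene F2. An Et2AlCl-promoted Diels–Alder reaction with methyl methacrylate then builds ring A through the other pair of bonds (C5–C4 and C2–C3) and gives 17 directly. Attack anti to the pseudoaxial C9 methyl with the ester endo should lead to the same configurations at C4 and C5. This bypasses steps 2–8 but does not use the ethano-bridge disconnection of this route.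

Step 4. The ylide may enolise the hindered ketone instead of adding, or may add from the equatorial side and give the epimeric oxirane, which would spoil the regiocontrol of step 8. Fallback, setting out from 9 and rejoining at 11: Wittig methylenation (Ph3P=CH2, toluene, heat) should give the exocyclic alkene F3. Iodohydrin formation (NIS, H2O/THF) should give the iodohydrin F4, with the iodonium on the less hindered axial face and water opening at the tertiary carbon from the opposite side. Silylation (TMSOTf, 2,6-lutidine) then gives 11. This replaces steps 4 and 5.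

Step 9. Markovnikov oxidation to the methyl ketone or olefin migration may compete with aldehyde formation. Fallback, setting out from 17 and rejoining at 18: chemoselective hydroboration of the terminal alkene with 9-BBN and oxidation (NaOH, H2O2) should give the primary alcohol F5, which Dess–Martin periodinane oxidises to 18.

**Further compounds**

F1 | step 6 | (5R,6S)-5,6-dimethyl-6-(prop-2-en-1-yl)cyclohex-1-en-1-yl trifluoromethanesulfonate | FC(F)(F)S(=O)(=O)OC1=CCC[C@@H](C)[C@]1(C)CC=C
F2 | step 6 | (5R,6S)-1-ethenyl-5,6-dimethyl-6-(prop-2-en-1-yl)cyclohex-1-ene | C=CC1=CCC[C@@H](C)[C@]1(C)CC=C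
F3 | step 4 | methyl (2S)-2-[(1S,3S,4R)-3,4-dimethyl-2-methylidene-3-(prop-2-en-1-yl)cyclohexyl]propanoate | COC(=O)[C@@H](C)[C@@H]1CC[C@@H](C)[C@](C)(CC=C)C1=C
F4 | step 4 | methyl (2S)-2-[(1S,2S,3S,4R)-2-hydroxy-2-(iodomethyl)-3,4-dimethyl-3-(prop-2-en-1-yl)cyclohexyl]propanoate | COC(=O)[C@@H](C)[C@@H]1CC[C@@H](C)[C@](C)(CC=C)[C@@]1(CI)O
F5 | step 9 | methyl (1S,5S,6R,8aR)-5-(3-hydroxypropyl)-1,5,6-trimethyl-1,2,3,5,6,7,8,8a-octahydronaphthalene-1-carboxylate | COC(=O)[C@@]1(C)CCC=C2[C@H]1CC[C@@H](C)[C@]2(C)CCCO
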